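**Plan**
- Ring atoms are numbered O1, C2 (stereocentre), C3, C4=C5, C6. The retrosynthesis first takes the acrylic acid back to an enol triflate, a C2 acetyl group and a C2 methyl ester. It then cuts the ring bonds C3–C4 and C6–O1 together, then the C5–chain bond, then one carbon of the homofarnesyl chain.
- Enabling feature: in the 3,6-dihydro-2H-pyran, O1–C2–C3 is a latent terminal epoxide (C3 electrophilic, O1 nucleophilic once opened). C4=C5–C6 is a Z-allyl unit that can be a vinyl nucleophile at C4 and an allyl electrophile at C6. The ring is their [3+3] union.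
- Forward: farnesyl bromide → homofarnesyl bromide → anti-carbomagnesiation of propargyl alcohol (a five-membered O–Mg–C chelate as temporary ring) and iodinolysis → Z-iodoalkenol → iodine–magnesium exchange and [3+3] annulation with methyl (R)-glycidate closes the only ring → methyl ketone → enol triflate → acrylic acid.
- Stereochemistry: C2 (R) is bought with methyl (R)-glycidate, and no bond to C2 is made or broken. The chain E-olefins come from (2E,6E)-farnesyl bromide. The ring-olefin geometry comes from the chelate-controlled carbomagnesiation.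

Key step: step 4

Remark: commercial (2E,6E)-farnesyl bromide is taken as geometrically pure; its two E-olefins are not touched anywhere in the route.

**Step 1**
Reactants: 1 (2E,6E)-1-bromo-3,7,11-trimethyldodeca-2,6,10-triene (farnesyl bromide), 2 (chloromethyl)dimethyl(propan-2-yloxy)silane
Product: 5 (3E,7E)-4,8,12-trimethyltrideca-3,7,11-trien-1-ol (homofarnesol), via silylmethyl Grignard reagent 3 (not isolated), via homofarnesyl alkoxysilane 4 (not isolated)
Conditions: 2, Mg, THF, 23 → 45 °C; 1, Li2CuCl4 (3 mol%), THF, −20 → 0 °C; then KF, KHCO3, 30% H2O2, THF–MeOH, 23 °C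
Reagents that add atoms: hydrogen peroxide, OO
Why: Copper-catalysed sp3–sp3 coupling of an (alkoxysilyl)methyl Grignard reagent with a primary allylic bromide should occur at the α-carbon with the E-olefins kept, and Tamao–Fleming oxidation of the C–Si bond should then give the homologous primary alcohol without touching the trisubstituted alkenes.

**Step 2**
Reactants: 5 (3E,7E)-4,8,12-trimethyltrideca-3,7,11-trien-1-ol
Product: 6 (3E,7E)-1-bromo-4,8,12-trimethyltrideca-3,7,11-triene (homofarnesyl bromide)
Conditions: CBr4, PPh3, 2,6-lutidine, CH2Cl2, 0 °C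
Reagents that add atoms: carbon tetrabromide, BrC(Br)(Br)Br
Why: Appel reaction, an SN2 displacement of the oxyphosphonium ion by bromide at a primary carbon under buffered conditions that should spare the acid-sensitive polyene.

**Step 3**
Reactants: 6 (3E,7E)-1-bromo-4,8,12-trimethyltrideca-3,7,11-triene, 7 prop-2-yn-1-ol (propargyl alcohol)
Product: 10 (2Z)-3-iodo-2-[(3E,7E)-4,8,12-trimethyltrideca-3,7,11-trien-1-yl]prop-2-en-1-ol, via homofarnesylmagnesium bromide 8 (not isolated), via chelated alkenylmagnesium alkoxide 9 (not isolated)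
Conditions: 6, Mg, THF, 23 °C; 7, EtMgBr (1.0 equiv), THF, 0 °C, then 8 (1.6 equiv), CuI (15 mol%), THF–Et2O, 0 → 23 °C; I2, −40 → 0 °C
Reagents that add atoms: iodine, [I][I]
Why: Copper-catalysed anti-carbomagnesiation of a propargylic alkoxide: the alkoxide directs the alkyl group to C2 and magnesium to C3 trans to it within a five-membered O–Mg–C chelate, so iodinolysis with retention should give only the Z-iodoalkene and fix the geometry of the future ring olefin.

**Step 4**
Reactants: 10 (2Z)-3-iodo-2-[(3E,7E)-4,8,12-trimethyltrideca-3,7,11-trien-1-yl]prop-2-en-1-ol, 11 methyl (2R)-oxirane-2-carboxylate (methyl (R)-glycidate)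
Product: 15 methyl (2R)-5-[(3E,7E)-4,8,12-trimethyltrideca-3,7,11-trien-1-yl]-3,6-dihydro-2H-pyran-2-carboxylate, via chloromagnesium alkenyl chelate 12 (not isolated), via diol dialkoxide 13 (not isolated), via allylic tosylate 14 (not isolated)
Conditions: i-PrMgCl·LiCl (2.1 equiv), THF, −20 → 0 °C; 11 (1.2 equiv), CuI (10 mol%), THF, −40 → −20 °C; TsCl (1.05 equiv), DMPU, −20 → 45 °C
Reagents that add atoms: none
Why: The first equivalent of i-PrMgCl·LiCl deprotonates the hydroxyl group of 10 and the second carries out a stereoretentive iodine–magnesium exchange, assisted by the cis alkoxide, to give the O–Mg–C chelate 12, whose vinylic carbon, as an alkenylcopper formed with catalytic CuI, should open the glycidate by SN2 attack at the unsubstituted epoxide carbon (bond C3–C4) and free the C2 oxygen as an alkoxide; TsCl should then sulfonylate the primary allylic alkoxide, and the C2 alkoxide displaces the sulfonate (bond C6–O1), so the epoxide and a vinyl-nucleophile/allyl-electrophile ambiphile are joined in a [3+3] annulation in which the former allylic oxygen of 10 leaves and the epoxide oxygen becomes O1. The closest known reaction types are the halogen–magnesium exchange of alkenyl iodides, the copper-catalysed opening of glycidic esters by alkenyl Grignard reagents and the one-flask cyclodehydration of diol dialkoxides with one equivalent of a sulfonyl chloride (intramolecular Williamson ether synthesis). The one ring formed, the dihydropyran, closes in the 6-exo-tet mode. No stereocentre is created: C2 comes unchanged from the (R)-glycidate because the nucleophile attacks the neighbouring CH2 and the C2–O bond is never broken, and the ring-olefin geometry is carried over from the Z-iodide. The step needs regioselective opening at the epoxide CH2 and chemoselectivity over the ester, which the unhindered ester-activated β-carbon and copper catalysis at −40 °C should secure, and it needs site-selective sulfonylation, which should follow because the primary allylic alkoxide is unhindered while the C2 alkoxide is secondary and chelated to the ester carbonyl. The Z geometry holds the sulfonate-bearing CH2 and the alkoxide arm on the same side of the double bond, so closure should be intramolecular, and the 2-iodopropane left by the exchange, a hindered secondary halide, should not compete as an electrophile.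

**Step 5**
Reactants: 15 methyl (2R)-5-[(3E,7E)-4,8,12-trimethyltrideca-3,7,11-trien-1-yl]-3,6-dihydro-2H-pyran-2-carboxylate
Product: 17 1-[(2R)-5-[(3E,7E)-4,8,12-trimethyltrideca-3,7,11-trien-1-yl]-3,6-dihydro-2H-pyran-2-yl]ethan-1-one, via Weinreb amide 16 (not isolated)
Conditions: MeNH(OMe)·HCl (1.5 equiv), i-PrMgCl (3.0 equiv), THF, −20 °C; MeMgBr (3 equiv), −20 → 0 °C; aq NH4Cl
Reagents that add atoms: methylmagnesium bromide, C[Mg]Br
Why: Weinreb ketone synthesis in one flask: the chloromagnesium amide of MeNH(OMe) aminolyses the methyl ester at −20 °C and the chelated tetrahedral adduct formed with MeMgBr releases the methyl ketone only on work-up, so over-addition should be avoided and C2, never enolised, should keep its configuration.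

**Step 6**
Reactants: 17 1-[(2R)-5-[(3E,7E)-4,8,12-trimethyltrideca-3,7,11-trien-1-yl]-3,6-dihydro-2H-pyran-2-yl]ethan-1-one
Product: 18 1-[(2R)-5-[(3E,7E)-4,8,12-trimethyltrideca-3,7,11-trien-1-yl]-3,6-dihydro-2H-pyran-2-yl]ethenyl trifluoromethanesulfonate
Conditions: PhNTf2 (1.2 equiv), then KN(SiMe3)2 (1.3 equiv) added slowly, THF, −78 °C
Reagents that add atoms: N-phenylbis(trifluoromethanesulfonimide), O=S(=O)(N(c1ccccc1)S(=O)(=O)C(F)(F)F)C(F)(F)F
Why: Kinetic enolate O-triflation: at −78 °C the hindered amide base should remove a proton from the unhindered methyl group rather than from the alkoxy-bearing C2–H, and the enolate is trapped at once by PhNTf2 already in the flask, which should give the terminal enol triflate and leave C2 untouched.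

**Step 7**
Reactants: 18 1-[(2R)-5-[(3E,7E)-4,8,12-trimethyltrideca-3,7,11-trien-1-yl]-3,6-dihydro-2H-pyran-2-yl]ethenyl trifluoromethanesulfonate
Product: 20 2-[(2R)-5-[(3E,7E)-4,8,12-trimethyltrideca-3,7,11-trien-1-yl]-3,6-dihydro-2H-pyran-2-yl]prop-2-enoic acid, via mixed carboxylic anhydride 19 (not isolated)
Conditions: Pd(OAc)2 (5 mol%), dppf (10 mol%), KOAc (4 equiv), CO (1 atm), DMSO, 23 → 50 °C; then H2O, dilute aq KHSO4
Reagents that add atoms: carbon monoxide, [C-]#[O+]; potassium acetate, CC(=O)[O-].[K+] (the hydroxyl oxygen comes from acetate or from water, depending on which carbonyl of 19 is hydrolysed); water, O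
Why: Palladium-catalysed hydroxycarbonylation of an enol triflate: oxidative addition to zerovalent palladium, CO insertion, capture of the acylpalladium by acetate to the mixed anhydride and hydrolysis on work-up should give the α-substituted acrylic acid directly under near-neutral conditions that spare the allylic ether stereocentre and the chain olefins.

**Compound list**
1 | (2E,6E)-1-bromo-3,7,11-trimethyldodeca-2,6,10-triene (farnesyl bromide) | BrC/C=C(\C)CC/C=C(\C)CCC=C(C)C | starting material
2 | (chloromethyl)dimethyl(propan-2-yloxy)silane | CC(C)O[Si](C)(C)CCl | starting material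
3 | chloro{[dimethyl(propan-2-yloxy)silyl]methyl}magnesium | CC(C)O[Si](C)(C)C[Mg]Cl | intermediate
4 | dimethyl(propan-2-yloxy)[(3E,7E)-4,8,12-trimethyltrideca-3,7,11-trien-1-yl]silane | CC(C)O[Si](C)(C)CC/C=C(\C)CC/C=C(\C)CCC=C(C)C | intermediate
5 | (3E,7E)-4,8,12-trimethyltrideca-3,7,11-trien-1-ol | OCC/C=C(\C)CC/C=C(\C)CCC=C(C)C | intermediate
6 | (3E,7E)-1-bromo-4,8,12-trimethyltrideca-3,7,11-triene | BrCC/C=C(\C)CC/C=C(\C)CCC=C(C)C | intermediate
7 | prop-2-yn-1-ol | C#CCO | starting material
8 | bromo[(3E,7E)-4,8,12-trimethyltrideca-3,7,11-trien-1-yl]magnesium | Br[Mg]CC/C=C(\C)CC/C=C(\C)CCC=C(C)C | intermediate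
9 | bromomagnesium (2Z)-3-(bromomagnesio)-2-[(3E,7E)-4,8,12-trimethyltrideca-3,7,11-trien-1-yl]prop-2-en-1-olate (O–Mg–C chelate) | Br[Mg]OC/C(=C\[Mg]Br)CC/C=C(\C)CC/C=C(\C)CCC=C(C)C | intermediate
10 | (2Z)-3-iodo-2-[(3E,7E)-4,8,12-trimethyltrideca-3,7,11-trien-1-yl]prop-2-en-1-ol | OC/C(=C\I)CC/C=C(\C)CC/C=C(\C)CCC=C(C)C | intermediate
11 | methyl (2R)-oxirane-2-carboxylate | COC(=O)[C@H]1CO1 | starting material
12 | chloromagnesium (2Z)-3-(chloromagnesio)-2-[(3E,7E)-4,8,12-trimethyltrideca-3,7,11-trien-1-yl]prop-2-en-1-olate (O–Mg–C chelate) | Cl[Mg]OC/C(=C\[Mg]Cl)CC/C=C(\C)CC/C=C(\C)CCC=C(C)C | intermediate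
13 | bis(chloromagnesium) dialkoxide of methyl (2R,4Z,8E,12E)-2-hydroxy-5-(hydroxymethyl)-9,13,17-trimethyloctadeca-4,8,12,16-tetraenoate | COC(=O)[C@H](O[Mg]Cl)C/C=C(\CO[Mg]Cl)CC/C=C(\C)CC/C=C(\C)CCC=C(C)C | intermediate
14 | chloromagnesium alkoxide of methyl (2R,4Z,8E,12E)-2-hydroxy-9,13,17-trimethyl-5-{[(4-methylbenzenesulfonyl)oxy]methyl}octadeca-4,8,12,16-tetraenoate | COC(=O)[C@H](O[Mg]Cl)C/C=C(\COS(=O)(=O)c1ccc(C)cc1)CC/C=C(\C)CC/C=C(\C)CCC=C(C)C | intermediate
15 | methyl (2R)-5-[(3E,7E)-4,8,12-trimethyltrideca-3,7,11-trien-1-yl]-3,6-dihydro-2H-pyran-2-carboxylate | COC(=O)[C@H]1CC=C(CC/C=C(\C)CC/C=C(\C)CCC=C(C)C)CO1 | intermediate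
16 | (2R)-N-methoxy-N-methyl-5-[(3E,7E)-4,8,12-trimethyltrideca-3,7,11-trien-1-yl]-3,6-dihydro-2H-pyran-2-carboxamide | CON(C)C(=O)[C@H]1CC=C(CC/C=C(\C)CC/C=C(\C)CCC=C(C)C)CO1 | intermediate
17 | 1-[(2R)-5-[(3E,7E)-4,8,12-trimethyltrideca-3,7,11-trien-1-yl]-3,6-dihydro-2H-pyran-2-yl]ethan-1-one | CC(=O)[C@H]1CC=C(CC/C=C(\C)CC/C=C(\C)CCC=C(C)C)CO1 | intermediate
18 | 1-[(2R)-5-[(3E,7E)-4,8,12-trimethyltrideca-3,7,11-trien-1-yl]-3,6-dihydro-2H-pyran-2-yl]ethenyl trifluoromethanesulfonate | C=C(OS(=O)(=O)C(F)(F)F)[C@H]1CC=C(CC/C=C(\C)CC/C=C(\C)CCC=C(C)C)CO1 | intermediate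
19 | acetic 2-[(2R)-5-[(3E,7E)-4,8,12-trimethyltrideca-3,7,11-trien-1-yl]-3,6-dihydro-2H-pyran-2-yl]prop-2-enoic anhydride | C=C(C(=O)OC(C)=O)[C@H]1CC=C(CC/C=C(\C)CC/C=C(\C)CCC=C(C)C)CO1 | intermediate
20 | 2-[(2R)-5-[(3E,7E)-4,8,12-trimethyltrideca-3,7,11-trien-1-yl]-3,6-dihydro-2H-pyran-2-yl]prop-2-enoic acid | C=C(C(=O)O)[C@H]1CC=C(CC/C=C(\C)CC/C=C(\C)CCC=C(C)C)CO1 | target

**Step count**
Total steps: 7. Longest linear sequence: 7 steps (1 → 5 → 6 → 10 → 15 → 17 → 18 → 20); compounds 2, 7 and 11 are bought.

**Steps most likely to fail**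

Step 4. The sulfonyl chloride may fail to discriminate between the two alkoxides, or ring closure of the magnesium alkoxide may be too slow, so that intermolecular etherification and ester exchange take over. The fallback separates the two bond formations; it sets out from 10 and 11 and comes back to the route at 15. The same metalation and copper-catalysed epoxide opening are stopped with aqueous NH4Cl, and the diol methyl (2R,4Z,8E,12E)-2-hydroxy-5-(hydroxymethyl)-9,13,17-trimethyloctadeca-4,8,12,16-tetraenoate F1 is isolated. The ring is then closed in a separate neutral step by Mitsunobu cyclodehydration (PPh3, diisopropyl azodicarboxylate, toluene, 0 → 23 °C). The unhindered primary allylic hydroxyl should be activated as the oxyphosphonium ion and the more acidic hydroxyl next to the ester should act as the nucleophile, so C2 should keep its configuration and 15 should result.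

Step 3. The carbomagnesiation may stall because the Grignard reagent is consumed by deprotonation of the alkyne C–H, which would give low conversion of a reagent that costs two steps. The fallback gives up the iodoalkene and builds 15 by ring-closing metathesis; it sets out from 11 and 1 and comes back at 15. Copper-catalysed opening of 11 with vinylmagnesium bromide (CuI, THF, −40 °C) should give methyl (2R)-2-hydroxypent-4-enoate F2. Separately, the dianion of 2-methylprop-2-en-1-ol (n-BuLi, TMEDA, Et2O) is alkylated with 1 to give 2-[(3E,7E)-4,8,12-trimethyltrideca-3,7,11-trien-1-yl]prop-2-en-1-ol F3. This is converted with CBr4 and PPh3 into (5E,9E)-2-(bromomethyl)-6,10,14-trimethylpentadeca-1,5,9,13-tetraene F4. O-Alkylation of F2 with F4 (Ag2O, Et2O, 23 °C, no strong base, so C2 is not epimerised) should give methyl (2R)-2-({2-[(3E,7E)-4,8,12-trimethyltrideca-3,7,11-trien-1-yl]prop-2-en-1-yl}oxy)pent-4-enoate F5. Ring-closing metathesis with the second-generation Grubbs catalyst (CH2Cl2, 40 °C) between the monosubstituted and the 1,1-disubstituted terminal alkenes should give 15; the trisubstituted chain olefins are too hindered to compete.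

Step 6. Enolisation may occur toward C2, giving the regioisomeric triflate and loss of configuration at C2 by proton exchange. The fallback avoids a ketone enolate altogether; it sets out from 15 and comes back at 20. Reduction of 15 with i-Bu2AlH (CH2Cl2, −78 °C) should give (2R)-5-[(3E,7E)-4,8,12-trimethyltrideca-3,7,11-trien-1-yl]-3,6-dihydro-2H-pyran-2-carbaldehyde F6. Ohira–Bestmann homologation (dimethyl (1-diazo-2-oxopropyl)phosphonate, K2CO3, MeOH, 0 °C) should give (2R)-2-ethynyl-5-[(3E,7E)-4,8,12-trimethyltrideca-3,7,11-trien-1-yl]-3,6-dihydro-2H-pyran F7. Markovnikov hydromethoxycarbonylation of the terminal alkyne (Pd(OAc)2, 2-pyridyldiphenylphosphine, MeSO3H, CO, MeOH, 45 °C) should give methyl 2-[(2R)-5-[(3E,7E)-4,8,12-trimethyltrideca-3,7,11-trien-1-yl]-3,6-dihydro-2H-pyran-2-yl]prop-2-enoate F8. Saponification (LiOH, THF–H2O, 0 → 23 °C) should give 20.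

**Further compounds**
F1 | step 4 | methyl (2R,4Z,8E,12E)-2-hydroxy-5-(hydroxymethyl)-9,13,17-trimethyloctadeca-4,8,12,16-tetraenoate | COC(=O)[C@H](O)C/C=C(\CO)CC/C=C(\C)CC/C=C(\C)CCC=C(C)C
F2 | step 3 | methyl (2R)-2-hydroxypent-4-enoate | COC(=O)[C@H](O)CC=C
F3 | step 3 | 2-[(3E,7E)-4,8,12-trimethyltrideca-3,7,11-trien-1-yl]prop-2-en-1-ol | C=C(CO)CC/C=C(\C)CC/C=C(\C)CCC=C(C)C
F4 | step 3 | (5E,9E)-2-(bromomethyl)-6,10,14-trimethylpentadeca-1,5,9,13-tetraene | C=C(CBr)CC/C=C(\C)CC/C=C(\C)CCC=C(C)C
F5 | step 3 | methyl (2R)-2-({2-[(3E,7E)-4,8,12-trimethyltrideca-3,7,11-trien-1-yl]prop-2-en-1-yl}oxy)pent-4-enoate | COC(=O)[C@H](OCC(=C)CC/C=C(\C)CC/C=C(\C)CCC=C(C)C)CC=C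
F6 | step 6 | (2R)-5-[(3E,7E)-4,8,12-trimethyltrideca-3,7,11-trien-1-yl]-3,6-dihydro-2H-pyran-2-carbaldehyde | O=C[C@H]1CC=C(CC/C=C(\C)CC/C=C(\C)CCC=C(C)C)CO1
F7 | step 6 | (2R)-2-ethynyl-5-[(3E,7E)-4,8,12-trimethyltrideca-3,7,11-trien-1-yl]-3,6-dihydro-2H-pyran | C#C[C@H]1CC=C(CC/C=C(\C)CC/C=C(\C)CCC=C(C)C)CO1
F8 | step 6 | methyl 2-[(2R)-5-[(3E,7E)-4,8,12-trimethyltrideca-3,7,11-trien-1-yl]-3,6-dihydro-2H-pyran-2-yl]prop-2-enoate | C=C(C(=O)OC)[C@H]1CC=C(CC/C=C(\C)CC/C=C(\C)CCC=C(C)C)CO1
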